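**Plan**

- Locants are those of the target hydroazulene: C1/C5 ring fusion, C2–C4 cyclopentene (C3=C4, CH3 on C4), C6 (OH), C7 (side chain C11–C15), C8, C9 (OAc), C10 (=CH2). β is the face of H-1, α the face of H-5.
- Retrosynthesis: remove the two acetates, then cut C14=C15 (cross-metathesis), C12–C13 (allylation of a lactone-derived aldehyde), the C11 methyl, the C10 methylene and O9. Then excise C9 from the seven-membered ring (cut C8–C9 and C9–C10, rejoin C8–C10) to give a trans-hydrindenone. Finally cut C7–C11 (radical cyclisation through an O6 tether), C3=C4 (ring-closing metathesis), and C1–C2 / C4–C5 (conjugate addition–alkylation).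
- Forward ring order: the six-membered ring is bought (enone 1), the cyclopentene is closed by metathesis, a temporary γ-lactone is built across O6/C7, and the seven-membered ring arises last by one-carbon ring expansion.
- Enabling feature: C10 is a ring ketone flanked by the methine C1 and the methylene C8, so a diazo carbon inserts next to C8 and becomes C9. The reagent's silyl group ends up as the C9=C10 enol silane, which directs oxygenation to C9; C10 then becomes the exocyclic methylene.
- Stereochemistry: C6 from (R)-1; C5 and C1 by anti 1,4-addition and trans alkylation; C7 by the tether; C9 by β-face epoxidation anti to the lactone; C11 by convex-face methylation; C12 by matched Brown allylation.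

Key step: step 8

Assumption: the C6 hydroxyl, wedged between the C5 and C7 methines and the C4 methyl, is taken to be acylated far more slowly than the C9 and C12 hydroxyls (step 15), and 1 is taken as a purchasable single enantiomer.

**Route**

Step 1
Reactants: 1 (R)-4-(tert-butyldimethylsilyloxy)cyclohex-2-en-1-one; 2 isopropenylmagnesium bromide; 3 allyl iodide
Product: 5 (2R,3S,4R)-2-allyl-4-(tert-butyldimethylsilyloxy)-3-(prop-1-en-2-yl)cyclohexan-1-one, via magnesium enolate 4 (not isolated)
Conditions: 2 (1.5 equiv), CuBr·SMe2 (10 mol %), THF, –78 °C; then 3 (3 equiv), HMPA, –78 → –20 °C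
Reagents that add atoms: isopropenylmagnesium bromide C=C(C)[Mg]Br; allyl iodide C=CCI
Why: Copper-catalysed conjugate addition should occur anti to the C6 silyloxy group (sets C5) and the enolate should be C-allylated trans to the new isopropenyl group (sets C1), as in three-component conjugate addition–enolate alkylation of 4-silyloxycyclohexenones.

Step 2
Reactants: 5 (2R,3S,4R)-2-allyl-4-(tert-butyldimethylsilyloxy)-3-(prop-1-en-2-yl)cyclohexan-1-one
Product: 6 trans-hydrindenone (3aR,7R,7aS)-7-(tert-butyldimethylsilyloxy)-1-methyl-3,3a,5,6,7,7a-hexahydro-4H-inden-4-one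
Conditions: second-generation Grubbs catalyst (H2IMes)(PCy3)Cl2Ru=CHPh (5 mol %), CH2Cl2, 40 °C
Reagents that add atoms: none
Why: Ring-closing metathesis of the vicinal, trans-diequatorial allyl and isopropenyl groups should close the cyclopentene with its C3=C4 trisubstituted alkene under neutral conditions that leave C1, C5 and C6 untouched.

Step 3
Reactants: 6 trans-hydrindenone
Product: 8 enone (3aR,7R,7aS)-7-(tert-butyldimethylsilyloxy)-1-methyl-3,3a,7,7a-tetrahydro-4H-inden-4-one, via trimethylsilyl enol ether 7 (not isolated)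
Conditions: LiN(i-Pr)2, Me3SiCl, THF, –78 °C; then Pd(OAc)2 (1.1 equiv), MeCN, 25 °C
Reagents that add atoms: none
Why: Kinetic deprotonation at the C8 methylene (not the C1 methine) followed by Saegusa–Ito dehydrogenation should give the C7=C8 enone that later accepts the tethered radical.

Step 4
Reactants: 8 enone
Product: 9 hydroxy enone (3aR,7R,7aS)-7-hydroxy-1-methyl-3,3a,7,7a-tetrahydro-4H-inden-4-one
Conditions: HF (48% aq.), MeCN, 0 °C
Reagents that add atoms: none
Why: Acidic fluoride desilylation should free the C6 hydroxyl as the anchor for the tether without base that could epimerise C1.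

Step 5
Reactants: 9 hydroxy enone; 10 ethyl vinyl ether
Product: 11 bromoacetal (3aR,7R,7aS)-7-(2-bromo-1-ethoxyethoxy)-1-methyl-3,3a,7,7a-tetrahydro-4H-inden-4-one (both acetal epimers)
Conditions: 10 (3 equiv), N-bromosuccinimide, CH2Cl2, –40 → 0 °C
Reagents that add atoms: ethyl vinyl ether C=COCC; N-bromosuccinimide O=C1CCC(=O)N1Br
Why: Bromonium activation of the enol ether and capture of the oxocarbenium ion by the C6 hydroxyl (Ueno–Stork haloacetal formation) should be much faster than any reaction of the ring alkene; the acetal configuration is inconsequential.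

Step 6
Reactants: 11 bromoacetal
Product: 12 tricyclic keto acetal (C10 ketone; cis-fused 2-ethoxyoxolane O6–C12–C11–C7 on the α face; both C12 epimers)
Conditions: Bu3SnH (slow addition), AIBN (cat.), benzene, 80 °C
Reagents that add atoms: none
Why: In the Ueno–Stork radical cyclisation the primary radical should add 5-exo-trig to the enone β-carbon C7, and the O6 tether forces a cis-fused oxolane, so the C7–C11 bond forms on the α face, cis to O6 (sets C7).

Step 7
Reactants: 12 tricyclic keto acetal
Product: 14 keto lactone (C10 ketone; γ-lactone O6–C12(=O)–C11H2–C7 cis-fused on the α face; H-1 β and H-5 α), via lactol 13 (not isolated)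
Conditions: CrO3, H2SO4, H2O, acetone, 0 °C
Reagents that add atoms: water O
Why: Jones oxidation should hydrolyse the cyclic acetal and oxidise the lactol to the γ-lactone, a Lewis-acid-stable temporary ring that masks O6 and C12; ketone and ring alkene are inert.

Step 8
Reactants: 14 keto lactone; 15 (trimethylsilyl)diazomethane
Product: 17 enol silane (seven-membered ring with C9=C10 and Me3SiO on C10; lactone and trans ring fusion unchanged), via α-silyl ketone 16 (not isolated)
Conditions: 15 (1.5 equiv), AlMe3 (2.2 equiv), CH2Cl2, –78 → –20 °C; cold NaHCO3 work-up; then toluene, 110 °C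
Reagents that add atoms: (trimethylsilyl)diazomethane C[Si](C)(C)C=[N+]=[N-]
Why: AlMe3 activates the C10 carbonyl, the diazo carbon of 15 adds to it, and the C8 methylene migrates from C10 to that carbon as N2 leaves (Tiffeneau–Demjanov-type 1,2-shift), inserting the future C9 between C10 and C8; heating then moves the silyl group from C9 to the carbonyl oxygen (1,3-Brook shift of the β-ketosilane) to give the C9=C10 enol silane. The closest known reactions are the organoaluminium-promoted homologation of cyclohexanones with (trimethylsilyl)diazomethane and the thermal isomerisation of β-ketosilanes to silyl enol ethers. The seven-membered ring is not closed end to end but arises by enlargement of the six-membered ring through 1,2-migration of a ring bond. No lasting stereocentre is created (C9 is stereogenic only in 16), and C1, C5, C6 and C7 are retained because the migrating carbon is a methylene and the conditions are non-enolising. The step needs migration of C8 in preference to the ring-fusion methine C1 and a single insertion; the less substituted, less hindered methylene migrates in this reaction class and the bulky α-silyl ketone resists a second addition. The silyl group delivered by the reagent thereby marks C9 for the oxidation of step 9.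

Step 9
Reactants: 17 enol silane
Product: 19 9β-hydroxy-10-ketone lactone, via silyloxy epoxide 18 (not isolated)
Conditions: dimethyldioxirane (1.05 equiv, acetone), CH2Cl2, –78 °C; then AcOH, H2O, THF, 0 °C
Reagents that add atoms: dimethyldioxirane CC1(C)OO1
Why: In this Rubottom oxidation the electron-rich enol silane should be epoxidised faster than the C3=C4 alkene and from the β face, anti to the α-disposed lactone carbon on C7 (sets C9); acid then opens the silyloxy epoxide without base, so C1 is not epimerised.

Step 10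
Reactants: 19 9β-hydroxy-10-ketone lactone; 20 dibromomethane
Product: 21 9β-hydroxy-10-methylene lactone
Conditions: Zn, 20, TiCl4, THF/CH2Cl2, 0 → 25 °C
Reagents that add atoms: dibromomethane BrCBr
Why: The non-basic Takai–Lombardo methylenation should convert the hindered, epimerisable C10 ketone into the exocyclic methylene without touching the lactone, C1 or C9.

Step 11
Reactants: 21 9β-hydroxy-10-methylene lactone; 22 iodomethane
Product: 24 (11S)-11-methyl lactone (CH3 on the convex face of the cis-fused lactone, trans to C8), via dilithium alkoxide enolate 23 (not isolated)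
Conditions: LiN(i-Pr)2 (2.2 equiv), THF, –78 °C; 22 (1.1 equiv), –78 → –40 °C; NH4Cl
Reagents that add atoms: iodomethane CI
Why: The lactone enolate (the C9 alkoxide is a spectator at low temperature) should be methylated on the convex face of the cis-fused bicyclic lactone, anti to the carbocycle, which sets C11.

Step 12
Reactants: 24 (11S)-11-methyl lactone
Product: 25 lactol (both C12 epimers)
Conditions: i-Bu2AlH (2.5 equiv), CH2Cl2, –78 °C; potassium sodium tartrate work-up
Reagents that add atoms: none
Why: Low-temperature hydride reduction of the γ-lactone should stop at the aluminium hemiacetal, giving the lactol as latent C12 aldehyde.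

Step 13
Reactants: 25 lactol; 26 (–)-B-allyldiisopinocampheylborane
Product: 27 6α,9β,12-triol with CH2CH=CH2 on C12 (12S)
Conditions: 26 (3 equiv), Et2O, –78 → 0 °C; then NaOH, H2O2
Reagents that add atoms: (–)-B-allyldiisopinocampheylborane C=CCB([C@@H]1C[C@@H]2C[C@H]([C@H]1C)C2(C)C)[C@@H]1C[C@@H]2C[C@H]([C@H]1C)C2(C)C
Why: Brown allylboration of the open hydroxy-aldehyde tautomer with the reagent derived from (+)-α-pinene should add to the Si face, which is also the Felkin–Anh face set by C11 (matched pair), giving 12S and releasing O6.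

Step 14
Reactants: 27 allyl triol; 28 2-methylbut-2-ene
Product: 29 6α,9β,12-triol with the complete side chain
Conditions: 28 (excess), second-generation Grubbs catalyst (H2IMes)(PCy3)Cl2Ru=CHPh (5 mol %), CH2Cl2, 40 °C
Reagents that add atoms: 2-methylbut-2-ene CC=C(C)C
Why: Cross-metathesis of the terminal alkene with excess 2-methylbut-2-ene should install the prenyl terminus, while the 1,1-disubstituted C10 methylene and the trisubstituted ring alkene are too hindered to react.

Step 15
Reactants: 29 triol; 30 acetic anhydride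
Product: 31 target CNP0151479.2 (9β,12-diacetate with free 6α-hydroxyl)
Conditions: 30 (2.5 equiv), pyridine, CH2Cl2, 0 → 25 °C
Reagents that add atoms: acetic anhydride CC(=O)OC(C)=O
Why: Uncatalysed acylation should acetylate the allylic C9 and the C12 hydroxyls, whereas the C6 hydroxyl, flanked by two methines and the C4 methyl, reacts far more slowly (sterically differentiated acetylation).

**Compound list**

1 | (R)-4-(tert-butyldimethylsilyloxy)cyclohex-2-en-1-one | O=C1C=C[C@H](O[Si](C)(C)C(C)(C)C)CC1 | starting material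
2 | isopropenylmagnesium bromide | C=C(C)[Mg]Br | starting material
3 | allyl iodide | C=CCI | starting material
4 | bromomagnesium enolate of (3S,4R)-4-(tert-butyldimethylsilyloxy)-3-(prop-1-en-2-yl)cyclohexanone (not isolated) | Br[Mg]OC1=C[C@@H](C(C)=C)[C@H](O[Si](C)(C)C(C)(C)C)CC1 | intermediate
5 | (2R,3S,4R)-2-allyl-4-(tert-butyldimethylsilyloxy)-3-(prop-1-en-2-yl)cyclohexan-1-one | O=C1[C@H](CC=C)[C@@H](C(C)=C)[C@H](O[Si](C)(C)C(C)(C)C)CC1 | intermediate
6 | trans-fused (3aR,7R,7aS)-7-(tert-butyldimethylsilyloxy)-1-methyl-3,3a,5,6,7,7a-hexahydro-4H-inden-4-one | O=C1[C@@H]2CC=C(C)[C@H]2[C@H](O[Si](C)(C)C(C)(C)C)CC1 | intermediate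
7 | kinetic trimethylsilyl enol ether of 6, C10=C8 (not isolated) | C[Si](C)(C)OC1=CC[C@@H](O[Si](C)(C)C(C)(C)C)[C@@H]2C(C)=CC[C@@H]12 | intermediate
8 | (3aR,7R,7aS)-7-(tert-butyldimethylsilyloxy)-1-methyl-3,3a,7,7a-tetrahydro-4H-inden-4-one | O=C1C=C[C@@H](O[Si](C)(C)C(C)(C)C)[C@@H]2C(C)=CC[C@@H]12 | intermediate
9 | (3aR,7R,7aS)-7-hydroxy-1-methyl-3,3a,7,7a-tetrahydro-4H-inden-4-one | O=C1C=C[C@@H](O)[C@@H]2C(C)=CC[C@@H]12 | intermediate
10 | ethyl vinyl ether | C=COCC | starting material
11 | (3aR,7R,7aS)-7-(2-bromo-1-ethoxyethoxy)-1-methyl-3,3a,7,7a-tetrahydro-4H-inden-4-one, both acetal epimers | O=C1C=C[C@@H](OC(CBr)OCC)[C@@H]2C(C)=CC[C@@H]12 | intermediate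
12 | tricyclic keto acetal: trans-hydrindenone (C10 ketone) with cis-fused 2-ethoxyoxolane O6–C12H(OEt)–C11H2–C7 on the α face, both C12 epimers | O=C1C[C@H]2CC(OCC)O[C@H]2[C@@H]3C(C)=CC[C@@H]13 | intermediate
13 | corresponding lactol, OH on C12 (not isolated) | O=C1C[C@H]2CC(O)O[C@H]2[C@@H]3C(C)=CC[C@@H]13 | intermediate
14 | keto lactone: trans-hydrindenone (C10 ketone, H-1 β, H-5 α) with γ-lactone O6–C12(=O)–C11H2–C7 cis-fused on the α face | O=C1C[C@H]2CC(=O)O[C@H]2[C@@H]3C(C)=CC[C@@H]13 | intermediate
15 | (trimethylsilyl)diazomethane | C[Si](C)(C)C=[N+]=[N-] | starting material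
16 | ring-expanded 9-(trimethylsilyl)-10-ketone lactone, C9 epimers (not isolated) | O=C1C([Si](C)(C)C)C[C@H]2CC(=O)O[C@H]2[C@@H]3C(C)=CC[C@@H]13 | intermediate
17 | hydroazulene enol silane: C9=C10 with Me3SiO on C10, C3=C4, trans ring fusion, α-face γ-lactone across O6/C7 | C[Si](C)(C)OC1=CC[C@H]2CC(=O)O[C@H]2[C@@H]3C(C)=CC[C@@H]13 | intermediate
18 | 9β,10β-epoxide of 17 with Me3SiO on C10 (not isolated) | C[Si](C)(C)O[C@@]12O[C@@H]1C[C@H]3CC(=O)O[C@H]3[C@@H]3C(C)=CC[C@@H]23 | intermediate
19 | (1R,5S,6R,7S,9R)-9β-hydroxy-10-ketone lactone | O=C1[C@H](O)C[C@H]2CC(=O)O[C@H]2[C@@H]3C(C)=CC[C@@H]13 | intermediate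
20 | dibromomethane | BrCBr | starting material
21 | (1R,5S,6R,7S,9R)-9β-hydroxy-10-methylene lactone | C=C1[C@H](O)C[C@H]2CC(=O)O[C@H]2[C@@H]3C(C)=CC[C@@H]13 | intermediate
22 | iodomethane | CI | starting material
23 | dilithium C9-alkoxide lactone enolate of 21 (not isolated) | [Li+].[Li+].C=C1[C@H]([O-])C[C@H]2C=C([O-])O[C@H]2[C@@H]3C(C)=CC[C@@H]13 | intermediate
24 | (1R,5S,6R,7S,9R,11S)-9β-hydroxy-10-methylene-11-methyl lactone, CH3 trans to C8 | C=C1[C@H](O)C[C@H]2[C@H](C)C(=O)O[C@H]2[C@@H]3C(C)=CC[C@@H]13 | intermediate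
25 | lactol of 24, OH on C12, both epimers | C=C1[C@H](O)C[C@H]2[C@H](C)C(O)O[C@H]2[C@@H]3C(C)=CC[C@@H]13 | intermediate
26 | (–)-B-allyldiisopinocampheylborane, from (+)-α-pinene | C=CCB([C@@H]1C[C@@H]2C[C@H]([C@H]1C)C2(C)C)[C@@H]1C[C@@H]2C[C@H]([C@H]1C)C2(C)C | starting material
27 | (1R,5S,6R,7S,9R,11S,12S)-6α,9β,12-triol with a 12-allyl terminus (side chain CH(CH3)–CH(OH)–CH2CH=CH2) | C=C1[C@H](O)C[C@@H]([C@H](C)[C@H](CC=C)O)[C@@H](O)[C@@H]2C(C)=CC[C@@H]12 | intermediate
28 | 2-methylbut-2-ene | CC=C(C)C | starting material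
29 | (1R,5S,6R,7S,9R,11S,12S)-6α,9β,12-triol with the complete side chain | C=C1[C@H](O)C[C@@H]([C@H](C)[C@H](CC=C(C)C)O)[C@@H](O)[C@@H]2C(C)=CC[C@@H]12 | intermediate
30 | acetic anhydride | CC(=O)OC(C)=O | starting material
31 | CNP0151479.2, (1R,5S,6R,7S,9R,11S,12S)-9,12-diacetoxy-6-hydroxy compound | C=C1[C@H](OC(C)=O)C[C@@H]([C@H](C)[C@H](CC=C(C)C)OC(C)=O)[C@@H](O)[C@@H]2C(C)=CC[C@@H]12 | target

Total step count: 15. Longest linear sequence: 15 steps (from 1).

**Steps most likely to fail**

Step 8. What may go wrong: migration of the ring-fusion carbon C1 in place of the C8 methylene, a second insertion, or protodesilylation before the silyl shift, which would erase the regiochemical marker. The fallback fixes the regiochemistry by kinetic enolisation instead of migratory aptitude; it sets out from 12 and returns to the route at 19. Compound 12 is enolised with LiN(i-Pr)2/Me3SiCl to the kinetic C10=C8 trimethylsilyl enol ether F1. Cyclopropanation with Et2Zn/CH2I2 gives the siloxycyclopropane F2. FeCl3 in DMF cleaves the internal cyclopropane bond to the β-chloro cycloheptanone F3, and NaOAc in MeOH eliminates HCl to the cycloheptenone acetal F4. CrO3/H2SO4 converts the acetal into the cycloheptenone lactone F5. 1,4-Hydrosilylation with Et3SiH and RhCl(PPh3)3 gives the triethylsilyl enol ether F6 (C9=C10), which is oxidised with dimethyldioxirane and then AcOH, as in step 9, to 19.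

Step 9. What may go wrong: epoxidation of the enol silane from the α face, giving the wrong configuration at C9, or competing epoxidation of the ring alkene. The fallback sets C9 under reagent control; it sets out from 17 and returns at 21. Compound 17 is oxidised (dimethyldioxirane, then AcOH) without regard to the face to the C9-epimeric hydroxy ketones F7. Methylenation with Zn/CH2Br2/TiCl4 gives the epimeric allylic alcohols F8, and Dess–Martin periodinane converges both to the α-methylene ketone F9. Reduction with catecholborane and (S)-2-methyl-CBS-oxazaborolidine, in which the methylene-bearing carbon acts as the large group, should give the 9R alcohol 21.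

Step 15. What may go wrong: an insufficient rate difference between the hydroxyl groups, leading to acetylation at O6 or incomplete acetylation at O12. The fallback replaces steric differentiation by orthogonal protection; it sets out from 24 and returns at 31. Compound 24 is silylated (Et3SiOTf, 2,6-lutidine) to the 9-O-triethylsilyl lactone F10. MeNH(OMe)·HCl/AlMe3 opens the lactone to the Weinreb amide F11 with a free C6 hydroxyl, which is capped with t-BuMe2SiOTf/2,6-lutidine to give the 6-O-tert-butyldimethylsilyl amide F12. i-Bu2AlH gives the aldehyde F13, and 26 gives the (12S)-homoallylic alcohol F14. PPTS in MeOH removes only the triethylsilyl group to give the 9,12-diol F15. Acetylation with 30 and DMAP gives the diacetate F16, and cross-metathesis with 28 (second-generation Grubbs catalyst (H2IMes)(PCy3)Cl2Ru=CHPh) gives the prenyl diacetate F17. HF·pyridine then frees O6 to give 31.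

**Further compounds**

F1 | step 8 | trimethylsilyl enol ether of 12 (C10=C8), acetal epimers | C[Si](C)(C)OC1=C[C@H]2CC(OCC)O[C@H]2[C@@H]3C(C)=CC[C@@H]13
F2 | step 8 | siloxycyclopropane (new CH2 bridging C8 and C10), acetal epimers | C[Si](C)(C)OC12CC1[C@H]3CC(OCC)O[C@H]3[C@@H]3C(C)=CC[C@@H]23
F3 | step 8 | 8-chloro-cycloheptan-10-one acetal | O=C1CC(Cl)[C@H]2CC(OCC)O[C@H]2[C@@H]3C(C)=CC[C@@H]13
F4 | step 8 | cyclohept-8-en-10-one acetal | O=C1C=C[C@H]2CC(OCC)O[C@H]2[C@@H]3C(C)=CC[C@@H]13
F5 | step 8 | cyclohept-8-en-10-one lactone | O=C1C=C[C@H]2CC(=O)O[C@H]2[C@@H]3C(C)=CC[C@@H]13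
F6 | step 8 | triethylsilyl enol ether (C9=C10), silyl analogue of 17 | CC[Si](CC)(CC)OC1=CC[C@H]2CC(=O)O[C@H]2[C@@H]3C(C)=CC[C@@H]13
F7 | step 9 | 9-hydroxy-10-ketone lactone as C9 epimers | O=C1C(O)C[C@H]2CC(=O)O[C@H]2[C@@H]3C(C)=CC[C@@H]13
F8 | step 9 | 9-hydroxy-10-methylene lactone as C9 epimers | C=C1C(O)C[C@H]2CC(=O)O[C@H]2[C@@H]3C(C)=CC[C@@H]13
F9 | step 9 | 10-methylene-9-ketone lactone | C=C1C(=O)C[C@H]2CC(=O)O[C@H]2[C@@H]3C(C)=CC[C@@H]13
F10 | step 15 | 9-O-triethylsilyl ether of 24 | C=C1[C@H](O[Si](CC)(CC)CC)C[C@H]2[C@H](C)C(=O)O[C@H]2[C@@H]3C(C)=CC[C@@H]13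
F11 | step 15 | Weinreb amide (C12) with free 6-hydroxyl and 9-O-triethylsilyl ether | C=C1[C@H](O[Si](CC)(CC)CC)C[C@@H]([C@H](C)C(=O)N(C)OC)[C@@H](O)[C@@H]2C(C)=CC[C@@H]12
F12 | step 15 | 6-O-tert-butyldimethylsilyl 9-O-triethylsilyl Weinreb amide | C=C1[C@H](O[Si](CC)(CC)CC)C[C@@H]([C@H](C)C(=O)N(C)OC)[C@@H](O[Si](C)(C)C(C)(C)C)[C@@H]2C(C)=CC[C@@H]12
F13 | step 15 | C12 aldehyde with both silyl ethers | C=C1[C@H](O[Si](CC)(CC)CC)C[C@@H]([C@H](C)C=O)[C@@H](O[Si](C)(C)C(C)(C)C)[C@@H]2C(C)=CC[C@@H]12
F14 | step 15 | (12S)-homoallylic alcohol with both silyl ethers | C=C1[C@H](O[Si](CC)(CC)CC)C[C@@H]([C@H](C)[C@H](CC=C)O)[C@@H](O[Si](C)(C)C(C)(C)C)[C@@H]2C(C)=CC[C@@H]12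
F15 | step 15 | 9,12-diol with 6-O-tert-butyldimethylsilyl ether | C=C1[C@H](O)C[C@@H]([C@H](C)[C@H](CC=C)O)[C@@H](O[Si](C)(C)C(C)(C)C)[C@@H]2C(C)=CC[C@@H]12
F16 | step 15 | 9,12-diacetate with 6-O-tert-butyldimethylsilyl ether, allyl terminus | C=C1[C@H](OC(C)=O)C[C@@H]([C@H](C)[C@H](CC=C)OC(C)=O)[C@@H](O[Si](C)(C)C(C)(C)C)[C@@H]2C(C)=CC[C@@H]12
F17 | step 15 | 9,12-diacetate with 6-O-tert-butyldimethylsilyl ether, prenyl terminus | C=C1[C@H](OC(C)=O)C[C@@H]([C@H](C)[C@H](CC=C(C)C)OC(C)=O)[C@@H](O[Si](C)(C)C(C)(C)C)[C@@H]2C(C)=CC[C@@H]12
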